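## The problem

Compound 16 is a honokiol-type biaryl in which the oxygen on position 1 of ring A (biaryl bond at position 2, allyl group at position 4) is bonded to the tertiary C4 of eudesmane-4α,11-diol (trans-fused rings C and D, eudesmane numbering, C15 the methyl on C4, C11 the side-chain carbinol carbon), while ring B, joined through its position 1, keeps an allyl group on position 3 and a free hydroxyl on position 4. The only ring-to-ring bond to be made is the biaryl bond; the difficult connection is the C4–O–aryl ether, which joins a fully substituted, neopentyl-like carbon to an arene that is electron-rich in the oxidation state of the target and therefore closed to nucleophilic substitution. The four stereocentres (C4, C5, C7, C10) all lie in the decalin; C5, C7 and C10 can be bought with the terpene, and the axial C10 methyl, which shields the β face of C4, is the element that can set the fourth (oxygen α and equatorial, C15 β and axial). The tertiary ether and the tertiary C11 carbinol ionise under acid, so protic and Lewis acidic deprotections are excluded at the end. The two allyl arenes are the other fragile feature: base, hydridopalladium species, hydrogenation and oxidants move or consume the terminal double bonds, so these should appear late. The ring B oxygen sits ortho to a benzylic carbon, so any leaving group on that carbon is a latent o-quinone methide unless the oxygen stays capped. The enabling feature is that both allyl groups hang on benzylic carbons (the CH2 on position 4 of ring A and the CH2 on position 3 of ring B): each can travel as a formyl group, the ring A formyl lies para to the ether oxygen and so makes a fluoride at position 1 displaceable by the hindered C4 alkoxide, the ring B formyl is simply that of a salicylaldehyde, and after reduction and bromination both carbons can take their vinyl group in one copper-catalysed operation.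

## Retrosynthesis

**16 to 15.** The two O–Si bonds are cut. Silicon on both oxygens is preferred to any acetal or benzyl-type group because fluoride is the one deprotection that leaves the acid-labile tertiary ether, the tertiary carbinol and the terminal alkenes alone. A triisopropylsilyl group is placed on the ring B oxygen and a triethylsilyl group on the C11 oxygen. The forward step only has to cleave a phenolic and a tertiary silyl ether.

**15 to 13 and 14.** Both benzylic CH2–CH bonds are cut, leading to the bis(bromomethyl) compound 13 and two equivalents of vinylmagnesium bromide 14. The neighbouring cut, at the aryl–CH2 bonds, would need palladium-mediated allylation of aryl halides, which risks migration of the double bond, or a Claisen rearrangement, which cannot reach the ring A position para to oxygen directly. The chosen cut places the reactive carbon where a formyl carbon is needed anyway. The precursor loses both alkenes. The forward reaction must substitute at two activated benzylic bromides without bromine–magnesium exchange and without moving the new double bonds.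

**13 to 12, 11 and 10.** The two C–Br bonds go back to the diol 12, this to the dialdehyde 11 and, by removal of the ring B silyl group, to the hydroxy dialdehyde 10. The silyl group is attached only after the biaryl coupling, because a silyl ether ortho to a formyl group is an activated phenoxide leaving group and would be at risk in aqueous base. The bulky triisopropylsilyl group is chosen over a smaller one because it resists migration from the phenol oxygen to the adjacent benzylic oxygen during the reduction.

**10 to 7 and 9, and 9 to 8.** The biaryl bond between position 2 of ring A and position 1 of ring B is cut. The bromine is left on the terpene-bearing half 7, where it comes at no cost with the fluoroarene, and boron is placed on the simple half 9, one step from 5-bromosalicylaldehyde 8. With this polarity the hindered partner only has to undergo oxidative addition, and the boronate has no ortho substituent. The precursors are a two-ring terpene ether and a commercial-grade arene.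

**7 to 4 and 5 (through 6).** The aryl–O bond at position 1 of ring A is cut, not the C4–O bond. Cutting on the arene side keeps C4 configured before the coupling and avoids a tertiary cation at C4, which would lose a proton. The price is a hindered alkoxide 6 as nucleophile, which is why the arene 5 carries fluoride as leaving group, a para formyl group and an ortho bromine. The C11 hydroxyl must be masked so that only the C4 oxygen can be deprotonated.

**4 to 3, 2 and 1.** The C15–H bond and, one step further back, the C4–O bond are cut: alcohol 4 comes from the spiro-epoxide 3 by hydride opening at C15, and 3 from the exocyclic alkene of 2 by epoxidation on the α face. Adding a methyl nucleophile to a C4 carbonyl group instead would bring the methyl in from the open α face and give the wrong epimer. Compound 2 is the C11 silyl ether of β-eudesmol 1, which supplies C5, C7 and C10.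

## Roads not taken

**Alternative 1:** The cut runs through ring C of the terpene (C1–C10 and C4–C5 bonds). In the forward sense (+)-dihydrocarvone A1, condensed with the matched enantiomer of a chiral primary benzylic amine, adds through its enamine tautomer to ethyl vinyl ketone A2 to create the quaternary C10, and an aldol condensation closes ring C to give (+)-α-cyperone A3.
- Merits: A1 and A2 are cheap bulk chemicals, the supply does not depend on a natural isolate, and the auxiliary overrides the substrate bias at C10.
- Weak points: A3 is far from 4. The C3 carbonyl has to be removed, the C4=C5 double bond has to become a trans ring fusion with a 4α oxygen and a 4β methyl, and the isopropenyl group has to be hydrated at C11. That is several further operations, each with its own selectivity question.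
- Comparison: on cost and independence of supply this road is better. The chosen plan sets against it that 1 already holds C5, C7, C10 and the C11 carbinol and reaches 4 in three steps. The road through A3 does nothing for the ether, the biaryl or the allyl groups, where the real risk lies.

**Alternative 2:** The cut is the C6–C7 bond together with the C11–O bond, followed by the transannular C5–C10 bond. A recombinant hedycaryol synthase ionises (2E,6E)-farnesyl diphosphate A4, closes the ten-membered ring and quenches the C11 cation with water to give (E,E)-hedycaryol A5, with C7 set by the enzyme.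
- Merits: one step from the acyclic A4 along the biosynthetic path. Protonation of A5 folds it to the eudesmane C4 cation, which in principle could be captured by an oxygen nucleophile with the correct configuration.
- Weak points: the enzyme and the supply of A4 limit the scale. A5 rearranges thermally to elemol A6. The acid-mediated closure ends mostly in proton loss, giving 1 and its double-bond isomers, and intermolecular capture by a hindered phenol is unlikely.
- Comparison: this road is more elegant in building the skeleton. The chosen plan sets against it that commercial 1 is the product of exactly this chemistry, so it buys what the road through A4 and A5 would make in two uncertain steps, and the aryl side is left unsolved there.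

**Alternative 3:** The cut is the C2–C3 bond of ring C together with the C4–O ether bond. In the forward sense elemol A6 and the phenol 3-bromo-4-hydroxybenzaldehyde A7 are treated with the dicationic divalent platinum complex [Pt(PhP(CH2CH2PPh2)2)](BF4)2 A8. Platinum binds the vinyl group of A6, the isopropenyl terminus C3 attacks C2 and closes ring C, and A7 captures the C4 cation from the equatorial α side. The proton set free cleaves the Pt–C1 bond and returns A8, giving 4α-(2-bromo-4-formylphenoxy)eudesman-11-ol A9.
- Merits: ring C, the C4 stereocentre and the difficult ether would form in one step from a cheap terpene alcohol. A9 is the desilylated counterpart of 7, so the biaryl coupling and the twofold vinylation could follow unchanged. Steps 1 to 4 would shrink to one and the hindered displacement would be avoided.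
- Weak points: an intermolecular, electron-poor phenol such as A7 has not been shown as the terminating nucleophile in such platinum-initiated cyclisations. Proton loss from the C4 cation and capture by the internal C11 hydroxyl of A6 should be faster. Protonolysis of the platinum–carbon bond in triphosphine complexes of the A8 type is slow, so turnover of A8 is doubtful.
- Comparison: if it worked, this road would be clearly better in step count and convergence. The chosen plan sets against it that each of the four steps it would replace is of a known type, that C4 is configured before the ether bond is made, and that addition–elimination on the arene cannot end in an alkene on the terpene side.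

Key step: step 10

Assumption: commercial 1 is taken as the natural (+)-enantiomer, whose C5, C7 and C10 configurations are those of the target; the C4 centre of the target is read as 4α-aryloxy, 4β-methyl.

## Route

Step 1
Reactants: 1 (+)-β-eudesmol
Product: 2 11-(triethylsilyloxy)eudesm-4(15)-ene
Conditions: TESOTf (1.3 equiv), 2,6-lutidine (2 equiv), CH2Cl2, −78 to 0 °C
Reagents that add atoms: triethylsilyl trifluoromethanesulfonate, CC[Si](CC)(CC)OS(=O)(=O)C(F)(F)F
Why: Silylation of a tertiary alcohol with a silyl triflate and a hindered pyridine base; the exocyclic alkene is inert, and capping the less hindered C11 hydroxyl first leaves C4 as the only alkoxide site later.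

Step 2
Reactants: 2 11-(triethylsilyloxy)eudesm-4(15)-ene
Product: 3 4α,15-epoxy-11-(triethylsilyloxy)eudesmane
Conditions: mCPBA (1.2 equiv), NaHCO3, CH2Cl2, 0 °C
Reagents that add atoms: 3-chloroperbenzoic acid, O=C(OO)c1cccc(Cl)c1
Why: Prilezhaev epoxidation; the peracid should approach the C4=C15 bond from the α face because the axial C10 methyl shields the β face, which places the oxirane oxygen α (equatorial) on C4, and the bicarbonate buffer protects the silyl ether and the epoxide from acid.

Step 3
Reactants: 3 4α,15-epoxy-11-(triethylsilyloxy)eudesmane
Product: 4 11-(triethylsilyloxy)eudesman-4α-ol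
Conditions: LiAlH4 (1.5 equiv), THF, 0 to 50 °C; H2O, aq NaOH
Reagents that add atoms: none
Why: SN2 opening of the spiro-epoxide by hydride at the unhindered primary C15, which turns C15 into the β (axial) methyl and leaves the C4–O bond, and so the α configuration at C4, untouched.

Step 4
Reactants: 4 11-(triethylsilyloxy)eudesman-4α-ol; 5 3-bromo-4-fluorobenzaldehyde
Product: 7 3-bromo-4-{[11-(triethylsilyloxy)eudesman-4α-yl]oxy}benzaldehyde, via potassium C4 alkoxide 6 (not isolated)
Conditions: KH (1.05 equiv), 18-crown-6 (1.1 equiv), THF, 0 °C to rt; then 5 (1.5 equiv), THF, 0 °C to rt
Reagents that add atoms: none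
Why: Nucleophilic aromatic substitution (addition–elimination): the crown-separated potassium alkoxide adds to the fluorine-bearing carbon, activated by the para formyl group and the ortho bromine, and fluoride leaves; the C4–O bond is not touched, so C4 keeps its configuration, and the aldehyde has no α-hydrogen to enolise.

Step 5
Reactants: 8 5-bromosalicylaldehyde
Product: 9 2-hydroxy-5-(4,4,5,5-tetramethyl-1,3,2-dioxaborolan-2-yl)benzaldehyde
Conditions: B2pin2 (1.1 equiv), Pd(dppf)Cl2 (3 mol %), KOAc (3 equiv), 1,4-dioxane, 85 °C
Reagents that add atoms: bis(pinacolato)diboron, CC1(C)OB(B2OC(C)(C)C(C)(C)O2)OC1(C)C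
Why: Miyaura borylation: zerovalent palladium inserts into the C–Br bond and acetate-assisted transmetalation from the diboron reagent delivers the boronate; the weak base KOAc tolerates the free phenol and the aldehyde.

Step 6
Reactants: 7 3-bromo-4-{[11-(triethylsilyloxy)eudesman-4α-yl]oxy}benzaldehyde; 9 2-hydroxy-5-(4,4,5,5-tetramethyl-1,3,2-dioxaborolan-2-yl)benzaldehyde
Product: 10 4'-hydroxy-6-{[11-(triethylsilyloxy)eudesman-4α-yl]oxy}biphenyl-3,3'-dicarbaldehyde
Conditions: 9 (1.3 equiv), Pd(OAc)2 (5 mol %), SPhos (10 mol %), K3PO4 (3 equiv), toluene/H2O 10:1, 80 °C
Reagents that add atoms: none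
Why: Suzuki–Miyaura coupling; the boronate has no ortho substituent, so the bromide next to the bulky tertiary alkoxy group only has to undergo oxidative addition, which the electron-rich biaryl phosphine favours, and both aldehydes, the phenoxide and the tertiary silyl ether tolerate aqueous phosphate.

Step 7
Reactants: 10 4'-hydroxy-6-{[11-(triethylsilyloxy)eudesman-4α-yl]oxy}biphenyl-3,3'-dicarbaldehyde
Product: 11 6-{[11-(triethylsilyloxy)eudesman-4α-yl]oxy}-4'-(triisopropylsilyloxy)biphenyl-3,3'-dicarbaldehyde
Conditions: TIPSCl (1.5 equiv), imidazole (3 equiv), DMF, rt
Reagents that add atoms: chlorotriisopropylsilane, CC(C)[Si](Cl)(C(C)C)C(C)C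
Why: Imidazole-mediated silylation of the only free hydroxyl, the phenol; the bulky silyl group is chosen because it resists migration to the neighbouring benzylic oxygen in the next step.

Step 8
Reactants: 11 6-{[11-(triethylsilyloxy)eudesman-4α-yl]oxy}-4'-(triisopropylsilyloxy)biphenyl-3,3'-dicarbaldehyde
Product: 12 3,3'-bis(hydroxymethyl)-6-{[11-(triethylsilyloxy)eudesman-4α-yl]oxy}-4'-(triisopropylsilyloxy)biphenyl
Conditions: iBu2AlH (2.6 equiv), CH2Cl2, −78 °C; aq potassium sodium tartrate
Reagents that add atoms: none
Why: Hydride reduction of both aryl aldehydes; aluminium alkoxides at −78 °C in a non-protic solvent are poor nucleophiles, which should suppress O-to-O silyl migration on ring B, and the neutral tartrate work-up spares both silyl ethers.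

Step 9
Reactants: 12 3,3'-bis(hydroxymethyl)-6-{[11-(triethylsilyloxy)eudesman-4α-yl]oxy}-4'-(triisopropylsilyloxy)biphenyl
Product: 13 3,3'-bis(bromomethyl)-6-{[11-(triethylsilyloxy)eudesman-4α-yl]oxy}-4'-(triisopropylsilyloxy)biphenyl
Conditions: CBr4 (2.6 equiv), PPh3 (2.6 equiv), solid NaHCO3, CH2Cl2, 0 °C; short silica pad, used at once
Reagents that add atoms: carbon tetrabromide, BrC(Br)(Br)Br
Why: Appel reaction: the alkoxyphosphonium ions of the two primary benzylic alcohols are displaced by bromide (SN2) in a near-neutral medium, the proton ending up in bromoform, so the tertiary ether and both silyl ethers should survive.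

Step 10
Reactants: 13 3,3'-bis(bromomethyl)-6-{[11-(triethylsilyloxy)eudesman-4α-yl]oxy}-4'-(triisopropylsilyloxy)biphenyl; 14 vinylmagnesium bromide
Product: 15 3,3'-diallyl-6-{[11-(triethylsilyloxy)eudesman-4α-yl]oxy}-4'-(triisopropylsilyloxy)biphenyl
Conditions: CuI (20 mol %), 2,2'-bipyridyl (20 mol %), 14 (3.0 equiv, slow addition), THF, −40 to 0 °C; aq NH4Cl at 0 °C
Reagents that add atoms: vinylmagnesium bromide (second equivalent of 14), C=C[Mg]Br
Why: Vinylmagnesium bromide transmetalates to CuI to give a vinylcuprate of monovalent copper, which attacks a benzylic C–Br bond in an SN2-type oxidative addition to give a benzyl(vinyl) species of trivalent copper; reductive elimination forms the CH2–CH bond and returns monovalent copper. The cycle runs once at each bromomethyl group, so two equivalents of 14 end up in 15, one as each vinyl group, and the excess only covers adventitious quenching. The closest known reaction type is the copper-catalysed coupling of benzylic halides with Grignard reagents, which is established for benzyl bromides and vinylmagnesium bromide. No ring closes and no stereocentre is formed or touched; C4, C5, C7 and C10 are remote spectators. The step needs substitution at both benzylic carbons to outrun bromine–magnesium exchange, which would lead to Wurtz-type dimers: both bromides are primary, unhindered and activated by an ortho or para oxygen, and catalytic copper with bipyridyl, low temperature and slow addition of 14 keep free Grignard reagent low. The new double bonds must stay terminal: the medium holds no palladium or hydride source, and the cold NH4Cl quench removes the base before the doubly activated CH2 groups can be deprotonated. Both oxygens are capped, so no equivalent of 14 is wasted and ring B cannot collapse to an o-quinone methide.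

Step 11
Reactants: 15 3,3'-diallyl-6-{[11-(triethylsilyloxy)eudesman-4α-yl]oxy}-4'-(triisopropylsilyloxy)biphenyl
Product: 16 3,3'-diallyl-6-{[11-hydroxyeudesman-4α-yl]oxy}biphenyl-4'-ol (the target)
Conditions: Bu4NF (4 equiv), THF, 0 °C to rt; aq NH4Cl
Reagents that add atoms: none
Why: Fluoride-induced desilylation driven by the Si–F bond; the phenolic silyl ether falls first and the tertiary triethylsilyl ether more slowly, and the non-acidic conditions leave the tertiary ether, the carbinol and the allyl groups alone.

## Compound list

1 | (+)-β-eudesmol (eudesm-4(15)-en-11-ol; 5α-H, 7β side chain, 10β-methyl) | C=C1CCC[C@]2(C)CC[C@@H](C(C)(C)O)C[C@H]21 | starting material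
2 | 11-(triethylsilyloxy)eudesm-4(15)-ene | C=C1CCC[C@]2(C)CC[C@@H](C(C)(C)O[Si](CC)(CC)CC)C[C@H]21 | intermediate
3 | 4α,15-epoxy-11-(triethylsilyloxy)eudesmane (oxirane oxygen α on C4, C15 β) | C1O[C@@]12CCC[C@]3(C)CC[C@@H](C(C)(C)O[Si](CC)(CC)CC)C[C@H]32 | intermediate
4 | 11-(triethylsilyloxy)eudesman-4α-ol (4α-OH, 4β-methyl) | O[C@]1(C)CCC[C@]2(C)CC[C@@H](C(C)(C)O[Si](CC)(CC)CC)C[C@H]21 | intermediate
5 | 3-bromo-4-fluorobenzaldehyde | O=Cc1ccc(F)c(Br)c1 | starting material
6 | potassium 11-(triethylsilyloxy)eudesman-4α-olate (potassium C4 alkoxide of 4, not isolated) | [K+].[O-][C@]1(C)CCC[C@]2(C)CC[C@@H](C(C)(C)O[Si](CC)(CC)CC)C[C@H]21 | intermediate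
7 | 3-bromo-4-{[11-(triethylsilyloxy)eudesman-4α-yl]oxy}benzaldehyde | O=Cc1ccc(O[C@]2(C)CCC[C@]3(C)CC[C@@H](C(C)(C)O[Si](CC)(CC)CC)C[C@H]32)c(Br)c1 | intermediate
8 | 5-bromosalicylaldehyde | O=Cc1cc(Br)ccc1O | starting material
9 | 2-hydroxy-5-(4,4,5,5-tetramethyl-1,3,2-dioxaborolan-2-yl)benzaldehyde | O=Cc1cc(B2OC(C)(C)C(C)(C)O2)ccc1O | intermediate
10 | 4'-hydroxy-6-{[11-(triethylsilyloxy)eudesman-4α-yl]oxy}biphenyl-3,3'-dicarbaldehyde | O=Cc1ccc(O[C@]2(C)CCC[C@]3(C)CC[C@@H](C(C)(C)O[Si](CC)(CC)CC)C[C@H]32)c(-c2ccc(O)c(C=O)c2)c1 | intermediate
11 | 6-{[11-(triethylsilyloxy)eudesman-4α-yl]oxy}-4'-(triisopropylsilyloxy)biphenyl-3,3'-dicarbaldehyde | O=Cc1ccc(O[C@]2(C)CCC[C@]3(C)CC[C@@H](C(C)(C)O[Si](CC)(CC)CC)C[C@H]32)c(-c2ccc(O[Si](C(C)C)(C(C)C)C(C)C)c(C=O)c2)c1 | intermediate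
12 | 3,3'-bis(hydroxymethyl)-6-{[11-(triethylsilyloxy)eudesman-4α-yl]oxy}-4'-(triisopropylsilyloxy)biphenyl | OCc1ccc(O[C@]2(C)CCC[C@]3(C)CC[C@@H](C(C)(C)O[Si](CC)(CC)CC)C[C@H]32)c(-c2ccc(O[Si](C(C)C)(C(C)C)C(C)C)c(CO)c2)c1 | intermediate
13 | 3,3'-bis(bromomethyl)-6-{[11-(triethylsilyloxy)eudesman-4α-yl]oxy}-4'-(triisopropylsilyloxy)biphenyl | BrCc1ccc(O[C@]2(C)CCC[C@]3(C)CC[C@@H](C(C)(C)O[Si](CC)(CC)CC)C[C@H]32)c(-c2ccc(O[Si](C(C)C)(C(C)C)C(C)C)c(CBr)c2)c1 | intermediate
14 | vinylmagnesium bromide | C=C[Mg]Br | starting material
15 | 3,3'-diallyl-6-{[11-(triethylsilyloxy)eudesman-4α-yl]oxy}-4'-(triisopropylsilyloxy)biphenyl | C=CCc1ccc(O[C@]2(C)CCC[C@]3(C)CC[C@@H](C(C)(C)O[Si](CC)(CC)CC)C[C@H]32)c(-c2ccc(O[Si](C(C)C)(C(C)C)C(C)C)c(CC=C)c2)c1 | intermediate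
16 | 3,3'-diallyl-6-{[11-hydroxyeudesman-4α-yl]oxy}biphenyl-4'-ol | C=CCc1ccc(O[C@]2(C)CCC[C@]3(C)CC[C@@H](C(C)(C)O)C[C@H]32)c(-c2ccc(O)c(CC=C)c2)c1 | target

## Step count and least certain steps

Total: 11 steps. Longest linear sequence: 10 steps (steps 1 to 4 and 6 to 11 from 1); step 5 is a one-step side branch from 8.

**Step 10 (key step).** The most likely failure is bromine–magnesium exchange at the activated benzylic bromides, followed by Wurtz-type homocoupling to dimers and oligomers, or an incomplete second substitution. Both bromides are electron-rich benzylic halides that also react with the Grignard reagent without copper. Fallback: 13 is coupled with two equivalents of tributyl(vinyl)stannane under Pd(PPh3)4 catalysis in THF at 50 °C (Stille coupling of benzylic bromides through a benzylpalladium bromide of divalent palladium), which avoids any free carbanion and returns directly at 15. No new compound lies on this path, so its entry F0 in the block below is empty. Its price is contact of the new alkenes with palladium, so the reaction would be stopped at full conversion.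

**Step 4.** The hindered tertiary alkoxide may attack the fluoroarene too slowly, so that reversible addition to the formyl group and hydride transfer between hemiacetal alkoxide and aldehyde (Tishchenko-type consumption of 5) take over. Fallback: 4 is deprotonated to 6 as before and treated with 3-bromo-4-fluorobenzonitrile, whose nitrile activates more strongly and offers no carbonyl group, to give 3-bromo-4-{[11-(triethylsilyloxy)eudesman-4α-yl]oxy}benzonitrile F1. Partial reduction with iBu2AlH in toluene at −78 °C and mild hydrolysis of the aldimine returns at 7.

**Step 2.** Facial selectivity of the epoxidation may be poor, since peracids have an intrinsic preference for axial attack on methylenecyclohexanes that works against the shielding by the C10 methyl; the β-epoxide would lead to the C4 epimer of 4. Fallback: 2 is treated with Hg(OAc)2 in THF/H2O, where water should open the mercurinium ion at C4 along the equatorial α trajectory, to give 15-(acetoxymercurio)-11-(triethylsilyloxy)eudesman-4α-ol F2. Reduction of the carbon–mercury bond with NaBH4 in aqueous NaOH returns at 4 (oxymercuration–demercuration), bypassing 3.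

**Step 9.** The bromide on the ring A benzylic carbon is para to an alkoxy group and the one on the ring B benzylic carbon is ortho to a silyloxy group, so ionisation on silica or on standing, followed by hydrolysis or self-alkylation of the electron-rich rings, is the likely loss. Fallback: 12 is converted with MsCl, LiCl and 2,4,6-collidine in DMF at 0 °C into 3,3'-bis(chloromethyl)-6-{[11-(triethylsilyloxy)eudesman-4α-yl]oxy}-4'-(triisopropylsilyloxy)biphenyl F3, which ionises less readily and can be purified. F3 is coupled with 14 under the CuI catalysis of step 10 (same bonds formed, chloride as leaving group, 0 °C to rt) and returns at 15.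

## Further compounds

F0 | step 10 | none | none
F1 | step 4 | 3-bromo-4-{[11-(triethylsilyloxy)eudesman-4α-yl]oxy}benzonitrile | N#Cc1ccc(O[C@]2(C)CCC[C@]3(C)CC[C@@H](C(C)(C)O[Si](CC)(CC)CC)C[C@H]32)c(Br)c1
F2 | step 2 | 15-(acetoxymercurio)-11-(triethylsilyloxy)eudesman-4α-ol | O[C@]1(C[Hg]OC(C)=O)CCC[C@]2(C)CC[C@@H](C(C)(C)O[Si](CC)(CC)CC)C[C@H]21
F3 | step 9 | 3,3'-bis(chloromethyl)-6-{[11-(triethylsilyloxy)eudesman-4α-yl]oxy}-4'-(triisopropylsilyloxy)biphenyl | ClCc1ccc(O[C@]2(C)CCC[C@]3(C)CC[C@@H](C(C)(C)O[Si](CC)(CC)CC)C[C@H]32)c(-c2ccc(O[Si](C(C)C)(C(C)C)C(C)C)c(CCl)c2)c1
A1 | alternative 1 | (+)-dihydrocarvone | C[C@@H]1CC[C@H](CC1=O)C(C)=C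
A2 | alternative 1 | ethyl vinyl ketone | C=CC(=O)CC
A3 | alternative 1 | (+)-α-cyperone | O=C1CC[C@]2(C)CC[C@@H](C(C)=C)CC2=C1C
A4 | alternative 2 | (2E,6E)-farnesyl diphosphate | CC(C)=CCC/C(C)=C/CC/C(C)=C/COP(=O)(O)OP(=O)(O)O
A5 | alternative 2 | (E,E)-hedycaryol | C1C[C@@H](C(C)(C)O)C/C=C(C)/CC/C=C(C)/1
A6 | alternative 2 | elemol | C=C[C@]1(C)CC[C@@H](C(C)(C)O)C[C@H]1C(C)=C
A7 | alternative 3 | 3-bromo-4-hydroxybenzaldehyde | O=Cc1ccc(O)c(Br)c1
A8 | alternative 3 | [Pt(PhP(CH2CH2PPh2)2)](BF4)2 | [Pt+2].c1ccc(cc1)P(CCP(c1ccccc1)c1ccccc1)CCP(c1ccccc1)c1ccccc1.F[B-](F)(F)F.F[B-](F)(F)F
A9 | alternative 3 | 4α-(2-bromo-4-formylphenoxy)eudesman-11-ol | O=Cc1ccc(O[C@]2(C)CCC[C@]3(C)CC[C@@H](C(C)(C)O)C[C@H]32)c(Br)c1
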